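## Retrosynthetic overview

1. Target 25 ⇐ keto epoxide 21, a glaucolide-type 1-oxo-4,5-epoxygermacr-7(11)-en-12,6-olide. Base removes C6–H, the epoxide opens (vinylogous E1cB, C4–O kept), and the C4 alkoxide adds across the ring to the C1 ketone to give the oxolane/hemiketal bridge; the side chain is finished by olefination in the same flask.
2. 21 ⇐ open-chain epoxy aldehyde 17. The ten-membered carbocycle is closed at C6–C7 (the bond the germacrene cyclase makes) by an alkenylchromium addition, and the C6 alkoxide closes the γ-lactone at once.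
3. 17 ⇐ ynoate 10. An iodide/formaldehyde three-component reaction gives the (Z)-β-iodoacrylate carrying C13; C4 is set in the open chain by Sharpless epoxidation.
4. 10 ⇐ aldehyde 6 + methyl propiolate (C8 by zinc alkynylation); 6 ⇐ aldehyde 2 from geranyl acetate + a crotyl unit (C10 by crotylboration).
5. Ring order: carbocycle and butenolide together (step 11), then the oxolane/hemiketal bridge (step 14).

Germacrane numbering (C1–C15) is used for the target and the macrocycles.

Assumption: the facial senses of the two reagent-controlled additions (Re-face attack for (E)-crotyl-(+)-Ipc2B in step 2 and for (R,R)-ProPhenol/Me2Zn in step 5) are taken from the accepted models; the antipodal reagent would be used if a model aldehyde showed the opposite sense.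

## Route

Step 1
Reactants: 1 geranyl acetate
Product: 2 (2E)-3-methyl-6-oxohex-2-en-1-yl acetate
Conditions: O3 (1.0 equiv), pyridine, CH2Cl2, −78 °C; Me2S, −78 °C to rt
Reagents that add atoms: ozone, [O-][O+]=O
Why: Chemoselective ozonolysis, because electrophilic ozone takes the electron-rich 6,7-alkene while the 2,3-alkene is deactivated by the allylic acetate; no stereocentre is formed.

Step 2
Reactants: 2 (2E)-3-methyl-6-oxohex-2-en-1-yl acetate; 3 trans-2-butene
Product: 4 (2E,6S,7R)-3,7-dimethylnona-2,8-diene-1,6-diol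
Conditions: 3, KOtBu, n-BuLi, THF, −78 to −45 °C; (+)-Ipc2BOMe, −78 °C; BF3·OEt2; 2, −78 °C; then NaOH, H2O2, 0 to 50 °C
Reagents that add atoms: trans-2-butene (3), C/C=C/C
Why: Brown crotylboration through a chair Zimmerman–Traxler transition state, in which the (E)-crotyl group gives the anti adduct and the (+)-Ipc2B reagent adds to the Re face, setting C7 of 4 (C10 of the target) as R and the carbinol as S (oxidised later), while the alkaline peroxide work-up also saponifies the acetate.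

Step 3
Reactants: 4 (2E,6S,7R)-3,7-dimethylnona-2,8-diene-1,6-diol
Product: 5 (2E,6S,7R)-1,6-bis[(tert-butyldimethylsilyl)oxy]-3,7-dimethylnona-2,8-diene
Conditions: TBSCl (2.6 equiv), imidazole, DMF, rt to 40 °C
Reagents that add atoms: tert-butyldimethylsilyl chloride, CC(C)(C)[Si](C)(C)Cl
Why: Imidazole-mediated silylation of both hydroxyls, which touches no stereocentre and masks C1 so that no ketone is present during the later ring closure.

Step 4
Reactants: 5 (2E,6S,7R)-1,6-bis[(tert-butyldimethylsilyl)oxy]-3,7-dimethylnona-2,8-diene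
Product: 6 (3R,4S,7E)-4,9-bis[(tert-butyldimethylsilyl)oxy]-3,7-dimethylnon-7-enal
Conditions: PdCl2(PhCN)2 (12 mol %), CuCl2·2H2O (12 mol %), AgNO2 (6 mol %), O2 (1 atm), t-BuOH/MeNO2 15:1, rt
Reagents that add atoms: dioxygen, O=O
Why: Aldehyde-selective (anti-Markovnikov) nitrite-modified Wacker oxidation of the monosubstituted alkene, with the trisubstituted alkene inert and the methyl-bearing centre untouched because it is β to the new carbonyl.

Step 5
Reactants: 6 (3R,4S,7E)-4,9-bis[(tert-butyldimethylsilyl)oxy]-3,7-dimethylnon-7-enal; 7 methyl propiolate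
Product: 8 methyl (4S,6R,7S,10E)-7,12-bis[(tert-butyldimethylsilyl)oxy]-4-hydroxy-6,10-dimethyldodec-10-en-2-ynoate
Conditions: Me2Zn (3 equiv), (R,R)-ProPhenol (20 mol %), Ph3PO (40 mol %), 7 (3 equiv), toluene, 0–4 °C
Reagents that add atoms: methyl propiolate (7), C#CC(=O)OC
Why: Trost ProPhenol dinuclear zinc alkynylation, in which the zinc acetylide is delivered to the Re face of the aldehyde inside the chiral pocket and sets C4 of 8 (C8 of the target) as S under catalyst control.

Step 6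
Reactants: 8 methyl (4S,6R,7S,10E)-7,12-bis[(tert-butyldimethylsilyl)oxy]-4-hydroxy-6,10-dimethyldodec-10-en-2-ynoate; 9 2-(diethoxyphosphoryl)propanoic acid
Product: 10 methyl (4S,6R,7S,10E)-7,12-bis[(tert-butyldimethylsilyl)oxy]-4-{[2-(diethoxyphosphoryl)propanoyl]oxy}-6,10-dimethyldodec-10-en-2-ynoate
Conditions: 9, DCC, DMAP (10 mol %), CH2Cl2, 0 °C to rt
Reagents that add atoms: 2-(diethoxyphosphoryl)propanoic acid (9), CCOP(=O)(OCC)C(C)C(=O)O
Why: Steglich esterification at oxygen with retention at C4; the phosphonate carbon is a 1:1 epimer mixture that becomes sp2 in step 14.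

Step 7
Reactants: 10 methyl (4S,6R,7S,10E)-7,12-bis[(tert-butyldimethylsilyl)oxy]-4-{[2-(diethoxyphosphoryl)propanoyl]oxy}-6,10-dimethyldodec-10-en-2-ynoate; 11 formaldehyde; 12 acetic anhydride
Product: 14 methyl (2Z,4S,6R,7S,10E)-2-(acetoxymethyl)-7,12-bis[(tert-butyldimethylsilyl)oxy]-4-{[2-(diethoxyphosphoryl)propanoyl]oxy}-3-iodo-6,10-dimethyldodeca-2,10-dienoate, via iodo alcohol 13 (not isolated)
Conditions: MgI2 (1.5 equiv), CH2O (gas from paraformaldehyde), CH2Cl2, 0 °C; then pyridine, Ac2O, DMAP (cat.), 0 °C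
Reagents that add atoms: MgI2, [Mg+2].[I-].[I-]; formaldehyde (11), C=O; acetic anhydride (12), CC(=O)OC(C)=O
Why: β-Iodo Morita–Baylis–Hillman (halo-aldol) three-component reaction, in which iodide adds to the ynoate β-carbon and the magnesium allenolate takes formaldehyde anti to iodine (trans-addition rule) to give the Z alkene with iodine cis to the ester, the magnesium alkoxide then being acetylated in the same flask.

Step 8
Reactants: 14 methyl (2Z,4S,6R,7S,10E)-2-(acetoxymethyl)-7,12-bis[(tert-butyldimethylsilyl)oxy]-4-{[2-(diethoxyphosphoryl)propanoyl]oxy}-3-iodo-6,10-dimethyldodeca-2,10-dienoate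
Product: 15 methyl (2Z,4S,6R,7S,10E)-2-(acetoxymethyl)-7-[(tert-butyldimethylsilyl)oxy]-4-{[2-(diethoxyphosphoryl)propanoyl]oxy}-12-hydroxy-3-iodo-6,10-dimethyldodeca-2,10-dienoate
Conditions: HF·pyridine, pyridine, THF, 0 °C
Reagents that add atoms: none
Why: Fluoride desilylation that is selective for the unhindered primary allylic silyl ether over the hindered secondary one; no stereocentre is touched.

Step 9
Reactants: 15 methyl (2Z,4S,6R,7S,10E)-2-(acetoxymethyl)-7-[(tert-butyldimethylsilyl)oxy]-4-{[2-(diethoxyphosphoryl)propanoyl]oxy}-12-hydroxy-3-iodo-6,10-dimethyldodeca-2,10-dienoate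
Product: 16 methyl (2Z,4S,6R,7S)-2-(acetoxymethyl)-7-[(tert-butyldimethylsilyl)oxy]-4-{[2-(diethoxyphosphoryl)propanoyl]oxy}-9-[(2S,3S)-3-(hydroxymethyl)-2-methyloxiran-2-yl]-3-iodo-6-methylnon-2-enoate
Conditions: Ti(OiPr)4 (20 mol %), L-(+)-DET (24 mol %), t-BuOOH, 4 Å sieves, CH2Cl2, −20 °C
Reagents that add atoms: tert-butyl hydroperoxide, CC(C)(C)OO
Why: Sharpless asymmetric epoxidation of the geraniol-type allylic alcohol, where L-(+)-DET delivers oxygen to the face that gives the (2S,3S)-epoxy alcohol as with geraniol, fixing C4 of the target as S while the electron-poor iodoacrylate alkene is left alone.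

Step 10
Reactants: 16 methyl (2Z,4S,6R,7S)-2-(acetoxymethyl)-7-[(tert-butyldimethylsilyl)oxy]-4-{[2-(diethoxyphosphoryl)propanoyl]oxy}-9-[(2S,3S)-3-(hydroxymethyl)-2-methyloxiran-2-yl]-3-iodo-6-methylnon-2-enoate
Product: 17 methyl (2Z,4S,6R,7S)-2-(acetoxymethyl)-7-[(tert-butyldimethylsilyl)oxy]-4-{[2-(diethoxyphosphoryl)propanoyl]oxy}-9-[(2S,3R)-3-formyl-2-methyloxiran-2-yl]-3-iodo-6-methylnon-2-enoate
Conditions: Dess–Martin periodinane, NaHCO3, CH2Cl2, 0 °C to rt
Reagents that add atoms: none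
Why: Dess–Martin oxidation of the only free hydroxyl to the α,β-epoxy aldehyde under buffered conditions, without epimerisation of the oxirane carbon (the descriptor changes from S to R only because the priorities change).

Step 11
Reactants: 17 methyl (2Z,4S,6R,7S)-2-(acetoxymethyl)-7-[(tert-butyldimethylsilyl)oxy]-4-{[2-(diethoxyphosphoryl)propanoyl]oxy}-9-[(2S,3R)-3-formyl-2-methyloxiran-2-yl]-3-iodo-6-methylnon-2-enoate
Product: 19 (1S,4S,5S,8S,10R)-13-acetoxy-1-[(tert-butyldimethylsilyl)oxy]-4,5-epoxygermacr-7(11)-en-12,6-olide 8-[2-(diethoxyphosphoryl)propanoate] (both C6 epimers), via seco hydroxy ester 18 (not isolated)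
Conditions: CrCl2 (10 equiv), NiCl2 (2 mol %), DMSO/THF 3:1, 2 mM (slow addition of 17), rt
Reagents that add atoms: none
Why: Nozaki–Hiyama–Kishi macrocyclisation, in which the alkenylchromium formed from the vinyl iodide under NiCl2 catalysis adds chemoselectively to the aldehyde to close C6–C7 (ten-membered ring) and the C6 alkoxide, cis to the ester, lactonises at once to the butenolide; C6 forms as an epimer mixture that is erased in step 14.

Step 12
Reactants: 19 (1S,4S,5S,8S,10R)-13-acetoxy-1-[(tert-butyldimethylsilyl)oxy]-4,5-epoxygermacr-7(11)-en-12,6-olide 8-[2-(diethoxyphosphoryl)propanoate]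
Product: 20 (1S,4S,5S,8S,10R)-13-acetoxy-4,5-epoxy-1-hydroxygermacr-7(11)-en-12,6-olide 8-[2-(diethoxyphosphoryl)propanoate] (both C6 epimers)
Conditions: HF·pyridine, excess pyridine, THF, 0 °C to rt
Reagents that add atoms: none
Why: Fluoride cleavage of the secondary silyl ether, with pyridine buffering to keep the epoxide closed; no stereocentre is touched.

Step 13
Reactants: 20 (1S,4S,5S,8S,10R)-13-acetoxy-4,5-epoxy-1-hydroxygermacr-7(11)-en-12,6-olide 8-[2-(diethoxyphosphoryl)propanoate]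
Product: 21 (4S,5S,8S,10R)-13-acetoxy-4,5-epoxy-1-oxogermacr-7(11)-en-12,6-olide 8-[2-(diethoxyphosphoryl)propanoate] (both C6 epimers)
Conditions: Dess–Martin periodinane, NaHCO3, CH2Cl2, 0 °C
Reagents that add atoms: none
Why: Dess–Martin oxidation of the C1 carbinol to the ketone, buffered and kept cold so that neither C10 epimerises nor acid opens the keto epoxide.

Step 14
Reactants: 21 (4S,5S,8S,10R)-13-acetoxy-4,5-epoxy-1-oxogermacr-7(11)-en-12,6-olide 8-[2-(diethoxyphosphoryl)propanoate]; 22 glycolaldehyde dimer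
Product: 25 (1R,4S,5E,8S,10R)-13-acetoxy-1,4-epoxy-1-hydroxy-8-{[(2E)-4-hydroxy-2-methylbut-2-enoyl]oxy}germacra-5,7(11)-dien-12,6-olide (CNP0154520.2), via hydroxy ketone 23 (not isolated), via hemiketal phosphonate 24 (not isolated)
Conditions: DBU (1.2 equiv), MeCN, 0 °C; then LiCl (5 equiv), 22 (1.5 equiv), DBU (1.5 equiv), 0 °C to rt
Reagents that add atoms: glycolaldehyde dimer (22), OC1COC(O)CO1
Why: Proposed new method: DBU removes the vinylogously acidic C6–H of the butenolide (both C6 epimers give the same furanolate), the anion breaks the C5–O bond of the epoxide in a vinylogous E1cB step that leaves the C4–O bond and so the 4S centre untouched and gives the ring-cis (5E) ylidene butenolide, the C4 alkoxide then adds across the ring to the C1 ketone to form the bridged hemiketal (C1 fixed as R by the bridge), and the phosphonate is finally olefinated with glycolaldehyde in a Masamune–Roush Horner–Wadsworth–Emmons reaction (E alkene); the closest known reactions are the DBU isomerisation of γ,δ-epoxy enoates to δ-hydroxy dienoates, the glaucolide-to-hirsutinolide rearrangement and LiCl/amine olefinations with glycolaldehyde dimer.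

## Compound list

1 | geranyl acetate | CC(C)=CCC/C(C)=C/COC(C)=O | starting material
2 | (2E)-3-methyl-6-oxohex-2-en-1-yl acetate | O=CCC/C(C)=C/COC(C)=O | intermediate
3 | trans-2-butene | C/C=C/C | starting material
4 | (2E,6S,7R)-3,7-dimethylnona-2,8-diene-1,6-diol | C=C[C@@H](C)[C@@H](O)CC/C(C)=C/CO | intermediate
5 | (2E,6S,7R)-1,6-bis[(tert-butyldimethylsilyl)oxy]-3,7-dimethylnona-2,8-diene | C=C[C@@H](C)[C@@H](O[Si](C)(C)C(C)(C)C)CC/C(C)=C/CO[Si](C)(C)C(C)(C)C | intermediate
6 | (3R,4S,7E)-4,9-bis[(tert-butyldimethylsilyl)oxy]-3,7-dimethylnon-7-enal | O=CC[C@@H](C)[C@@H](O[Si](C)(C)C(C)(C)C)CC/C(C)=C/CO[Si](C)(C)C(C)(C)C | intermediate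
7 | methyl propiolate | C#CC(=O)OC | starting material
8 | methyl (4S,6R,7S,10E)-7,12-bis[(tert-butyldimethylsilyl)oxy]-4-hydroxy-6,10-dimethyldodec-10-en-2-ynoate | COC(=O)C#C[C@@H](O)C[C@@H](C)[C@@H](O[Si](C)(C)C(C)(C)C)CC/C(C)=C/CO[Si](C)(C)C(C)(C)C | intermediate
9 | 2-(diethoxyphosphoryl)propanoic acid (racemic) | CCOP(=O)(OCC)C(C)C(=O)O | starting material
10 | methyl (4S,6R,7S,10E)-7,12-bis[(tert-butyldimethylsilyl)oxy]-4-{[2-(diethoxyphosphoryl)propanoyl]oxy}-6,10-dimethyldodec-10-en-2-ynoate | COC(=O)C#C[C@@H](OC(=O)C(C)P(=O)(OCC)OCC)C[C@@H](C)[C@@H](O[Si](C)(C)C(C)(C)C)CC/C(C)=C/CO[Si](C)(C)C(C)(C)C | intermediate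
11 | formaldehyde | C=O | starting material
12 | acetic anhydride | CC(=O)OC(C)=O | starting material
13 | methyl (2Z,4S,6R,7S,10E)-7,12-bis[(tert-butyldimethylsilyl)oxy]-4-{[2-(diethoxyphosphoryl)propanoyl]oxy}-2-(hydroxymethyl)-3-iodo-6,10-dimethyldodeca-2,10-dienoate (as its magnesium alkoxide) | COC(=O)/C(CO)=C(\I)[C@@H](OC(=O)C(C)P(=O)(OCC)OCC)C[C@@H](C)[C@@H](O[Si](C)(C)C(C)(C)C)CC/C(C)=C/CO[Si](C)(C)C(C)(C)C | intermediate
14 | methyl (2Z,4S,6R,7S,10E)-2-(acetoxymethyl)-7,12-bis[(tert-butyldimethylsilyl)oxy]-4-{[2-(diethoxyphosphoryl)propanoyl]oxy}-3-iodo-6,10-dimethyldodeca-2,10-dienoate | COC(=O)/C(COC(C)=O)=C(\I)[C@@H](OC(=O)C(C)P(=O)(OCC)OCC)C[C@@H](C)[C@@H](O[Si](C)(C)C(C)(C)C)CC/C(C)=C/CO[Si](C)(C)C(C)(C)C | intermediate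
15 | methyl (2Z,4S,6R,7S,10E)-2-(acetoxymethyl)-7-[(tert-butyldimethylsilyl)oxy]-4-{[2-(diethoxyphosphoryl)propanoyl]oxy}-12-hydroxy-3-iodo-6,10-dimethyldodeca-2,10-dienoate | COC(=O)/C(COC(C)=O)=C(\I)[C@@H](OC(=O)C(C)P(=O)(OCC)OCC)C[C@@H](C)[C@@H](O[Si](C)(C)C(C)(C)C)CC/C(C)=C/CO | intermediate
16 | methyl (2Z,4S,6R,7S)-2-(acetoxymethyl)-7-[(tert-butyldimethylsilyl)oxy]-4-{[2-(diethoxyphosphoryl)propanoyl]oxy}-9-[(2S,3S)-3-(hydroxymethyl)-2-methyloxiran-2-yl]-3-iodo-6-methylnon-2-enoate | COC(=O)/C(COC(C)=O)=C(\I)[C@@H](OC(=O)C(C)P(=O)(OCC)OCC)C[C@@H](C)[C@@H](O[Si](C)(C)C(C)(C)C)CC[C@]1(C)O[C@H]1CO | intermediate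
17 | methyl (2Z,4S,6R,7S)-2-(acetoxymethyl)-7-[(tert-butyldimethylsilyl)oxy]-4-{[2-(diethoxyphosphoryl)propanoyl]oxy}-9-[(2S,3R)-3-formyl-2-methyloxiran-2-yl]-3-iodo-6-methylnon-2-enoate | COC(=O)/C(COC(C)=O)=C(\I)[C@@H](OC(=O)C(C)P(=O)(OCC)OCC)C[C@@H](C)[C@@H](O[Si](C)(C)C(C)(C)C)CC[C@]1(C)O[C@H]1C=O | intermediate
18 | seco hydroxy ester: ten-membered carbocycle with C6–OH, exocyclic C7=C11 bearing CO2Me (cis to C6) and CH2OAc, 4,5-epoxide, C1–OTBS, C8 phosphonopropanoate (C6 epimers) | COC(=O)/C(COC(C)=O)=C1\C(O)[C@@H]2O[C@@]2(C)CC[C@H](O[Si](C)(C)C(C)(C)C)[C@H](C)C[C@@H]1OC(=O)C(C)P(=O)(OCC)OCC | intermediate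
19 | (1S,4S,5S,8S,10R)-13-acetoxy-1-[(tert-butyldimethylsilyl)oxy]-4,5-epoxygermacr-7(11)-en-12,6-olide 8-[2-(diethoxyphosphoryl)propanoate] (C6 epimers) | CC(=O)OCC1=C2C(OC1=O)[C@@H]3O[C@@]3(C)CC[C@H](O[Si](C)(C)C(C)(C)C)[C@H](C)C[C@@H]2OC(=O)C(C)P(=O)(OCC)OCC | intermediate
20 | (1S,4S,5S,8S,10R)-13-acetoxy-4,5-epoxy-1-hydroxygermacr-7(11)-en-12,6-olide 8-[2-(diethoxyphosphoryl)propanoate] (C6 epimers) | CC(=O)OCC1=C2C(OC1=O)[C@@H]3O[C@@]3(C)CC[C@H](O)[C@H](C)C[C@@H]2OC(=O)C(C)P(=O)(OCC)OCC | intermediate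
21 | (4S,5S,8S,10R)-13-acetoxy-4,5-epoxy-1-oxogermacr-7(11)-en-12,6-olide 8-[2-(diethoxyphosphoryl)propanoate] (C6 epimers) | CC(=O)OCC1=C2C(OC1=O)[C@@H]3O[C@@]3(C)CCC(=O)[C@H](C)C[C@@H]2OC(=O)C(C)P(=O)(OCC)OCC | intermediate
22 | glycolaldehyde dimer (2,5-dihydroxy-1,4-dioxane) | OC1COC(O)CO1 | starting material
23 | (4S,5E,8S,10R)-13-acetoxy-4-hydroxy-1-oxogermacra-5,7(11)-dien-12,6-olide 8-[2-(diethoxyphosphoryl)propanoate] | CC(=O)OCC1=C2/C(=C\[C@@](C)(O)CCC(=O)[C@H](C)C[C@@H]2OC(=O)C(C)P(=O)(OCC)OCC)OC1=O | intermediate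
24 | (1R,4S,5E,8S,10R)-13-acetoxy-1,4-epoxy-1-hydroxygermacra-5,7(11)-dien-12,6-olide 8-[2-(diethoxyphosphoryl)propanoate] | CC(=O)OCC1=C2/C(=C\[C@]3(C)CC[C@@](O)(O3)[C@H](C)C[C@@H]2OC(=O)C(C)P(=O)(OCC)OCC)OC1=O | intermediate
25 | (1R,4S,5E,8S,10R)-13-acetoxy-1,4-epoxy-1-hydroxy-8-{[(2E)-4-hydroxy-2-methylbut-2-enoyl]oxy}germacra-5,7(11)-dien-12,6-olide (CNP0154520.2) | CC(=O)OCC1=C2/C(=C\[C@]3(C)CC[C@@](O)(O3)[C@H](C)C[C@@H]2OC(=O)/C(C)=C/CO)OC1=O | target

## Step count and risks

Total steps: 14. Longest linear sequence: 14 (geranyl acetate to 25); all other inputs are purchased.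

Three steps most likely to fail:

Step 7 (iodide/formaldehyde three-component reaction on an internal ynoate). The risks are sluggish iodide addition to a β-substituted ynoate, the E/Z outcome of the tetrasubstituted alkene, and SN2′ loss of the C4 carboxylate. The fallback sets out from 8 and returns at 14. The free γ-hydroxy ynoate 8 is treated with MgI2/CH2O so that the magnesium alkoxide on C4 delivers formaldehyde to its own side, giving the (Z)-iodo diol F1; any E isomer lactonises to an iodobutenolide and is removed on silica. The primary hydroxyl is then acetylated selectively (AcCl, 2,4,6-collidine, −78 °C) to the monoacetate F2, and the secondary hydroxyl is esterified with 9 (DCC, DMAP) to give 14.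

Step 11 (ten-membered ring closure by a tetrasubstituted alkenylchromium onto an epoxy aldehyde). The risks are oligomerisation, β-elimination of the C8 carboxylate from the alkenylchromium to an allene, and decomposition of the epoxy aldehyde by Lewis-acidic chromium salts. The fallback sets out from 15 and returns at 19; it closes the ring before the epoxide exists. Allylic alcohol 15 is oxidised with MnO2 to the enal F3, which is cyclised with CrCl2/NiCl2 under the same dilution to the macrocyclic dienolide F4. The 4,5-alkene is then epoxidised on the ring with the L-fructose-derived Shi ketone/Oxone (reagent control for 4S,5S; short contact time because the doubly allylic C6–H is base-sensitive) to give 19.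

Step 14 (one-flask epoxide opening, hemiketal bridge and olefination). The risks are: a competing transannular vinylogous aldol to a cadinanolide-type C1–C6 bond (reversible under DBU, whereas the epoxide opening is not); loss of the C13 acetate from the furanolate; C10 epimerisation through the open keto form; self-condensation of glycolaldehyde; and lactonisation of any Z olefin. The fallback sets out from 21 and returns at 25. Compound 21 is treated with DBU alone and the hemiketal phosphonate 24 is isolated. It is olefinated with monomeric (tert-butyldimethylsilyloxy)acetaldehyde (LiCl, iPr2NEt, MeCN) to the silyl-protected hydroxytiglate F5, and the silyl group is removed with HF·pyridine/pyridine to give 25.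

Further compounds

F1 | step 7 | methyl (2Z,4S,6R,7S,10E)-7,12-bis[(tert-butyldimethylsilyl)oxy]-4-hydroxy-2-(hydroxymethyl)-3-iodo-6,10-dimethyldodeca-2,10-dienoate | COC(=O)/C(CO)=C(\I)[C@@H](O)C[C@@H](C)[C@@H](O[Si](C)(C)C(C)(C)C)CC/C(C)=C/CO[Si](C)(C)C(C)(C)C
F2 | step 7 | methyl (2Z,4S,6R,7S,10E)-2-(acetoxymethyl)-7,12-bis[(tert-butyldimethylsilyl)oxy]-4-hydroxy-3-iodo-6,10-dimethyldodeca-2,10-dienoate | COC(=O)/C(COC(C)=O)=C(\I)[C@@H](O)C[C@@H](C)[C@@H](O[Si](C)(C)C(C)(C)C)CC/C(C)=C/CO[Si](C)(C)C(C)(C)C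
F3 | step 11 | methyl (2Z,4S,6R,7S,10E)-2-(acetoxymethyl)-7-[(tert-butyldimethylsilyl)oxy]-4-{[2-(diethoxyphosphoryl)propanoyl]oxy}-3-iodo-6,10-dimethyl-12-oxododeca-2,10-dienoate | COC(=O)/C(COC(C)=O)=C(\I)[C@@H](OC(=O)C(C)P(=O)(OCC)OCC)C[C@@H](C)[C@@H](O[Si](C)(C)C(C)(C)C)CC/C(C)=C/C=O
F4 | step 11 | (1S,4E,8S,10R)-13-acetoxy-1-[(tert-butyldimethylsilyl)oxy]germacra-4,7(11)-dien-12,6-olide 8-[2-(diethoxyphosphoryl)propanoate] (C6 epimers) | CC(=O)OCC1=C2C(OC1=O)/C=C(C)/CC[C@H](O[Si](C)(C)C(C)(C)C)[C@H](C)C[C@@H]2OC(=O)C(C)P(=O)(OCC)OCC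
F5 | step 14 | (1R,4S,5E,8S,10R)-13-acetoxy-8-{[(2E)-4-[(tert-butyldimethylsilyl)oxy]-2-methylbut-2-enoyl]oxy}-1,4-epoxy-1-hydroxygermacra-5,7(11)-dien-12,6-olide | CC(=O)OCC1=C2/C(=C\[C@]3(C)CC[C@@](O)(O3)[C@H](C)C[C@@H]2OC(=O)/C(C)=C/CO[Si](C)(C)C(C)(C)C)OC1=O
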